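Ring B of the 2α-hydroxylabd-7-ene core is cut at C6–C7 and C9–C10, which divides the twenty-carbon skeleton into two ten-carbon halves: ring A carrying C6 as an exocyclic methylene (from actinol) and the chain C7–C9/C11–C16 as an (E)-enal (from (S)-citronellol). One Lewis-acid operation, a formal [3+3] annulation, joins them: a carbonyl-ene reaction forms C6–C7 and shifts the alkene to C5=C10, then ionisation of the allylic alkoxide lets C10 close onto C9 and proton loss gives the 5,7-diene. The step exploits the allyl unit C6–C5–C10 of ring A and the 2-methylallyl unit C7–C8–C9 of ring B; hydrogenation then sets C5.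

Key step: step 5

Assumption: (4R,6R)-actinol 1 and (S)-citronellol 4 are bought enantiopure; atoms carry labdane numbers (decalin C1–C10, side chain C11–C16, C17 on C8, C18/C19 on C4, C20 on C10).

Step 1
Reactants: 1 (4R,6R)-4-hydroxy-2,2,6-trimethylcyclohexan-1-one (actinol)
Product: 2 (4R,6R)-4-[(tert-butyldimethylsilyl)oxy]-2,2,6-trimethylcyclohexan-1-one
Conditions: TBSCl, imidazole, DMF, rt
Reagents that add atoms: tert-butyldimethylsilyl chloride, CC(C)(C)[Si](C)(C)Cl
Why: Silyl ether formation protects the unhindered secondary alcohol (the later C2 oxygen) without touching either stereocentre.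

Step 2
Reactants: 2 (4R,6R)-4-[(tert-butyldimethylsilyl)oxy]-2,2,6-trimethylcyclohexan-1-one
Product: 3 tert-butyldimethyl{[(1R,5R)-3,3,5-trimethyl-4-methylidenecyclohexyl]oxy}silane
Conditions: Ph3PCH3Br, KOtBu, toluene, 90 °C
Reagents that add atoms: methyltriphenylphosphonium bromide, C[P+](c1ccccc1)(c1ccccc1)c1ccccc1.[Br-]
Why: Wittig methylenation at elevated temperature converts the hindered ketone into the exocyclic alkene (C5=C6), and any epimerisation of the methyl-bearing centre is harmless because that centre becomes sp2 in step 5.

Step 3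
Reactants: 4 (S)-citronellol, (3S)-3,7-dimethyloct-6-en-1-ol
Product: 5 (3S)-3,7-dimethyloct-6-en-1-yl acetate
Conditions: Ac2O, pyridine, DMAP (cat.), CH2Cl2, 0 °C → rt
Reagents that add atoms: acetic anhydride, CC(=O)OC(C)=O
Why: Acylation of the primary alcohol gives an acetate that should survive SeO2, the aluminium Lewis acids and hydrogenation and is later removed without touching a silyl ether.

Step 4
Reactants: 5 (3S)-3,7-dimethyloct-6-en-1-yl acetate
Product: 6 (3S,6E)-3,7-dimethyl-8-oxooct-6-en-1-yl acetate
Conditions: SeO2 (1.2 equiv), 1,4-dioxane, 80 °C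
Reagents that add atoms: selenium dioxide, O=[Se]=O
Why: Riley oxidation (ene reaction, then [2,3]-sigmatropic shift) attacks the methyl group trans to the chain and a full equivalent of SeO2 carries it on to the (E)-enal, which fixes the alkene geometry needed in step 5.

Step 5
Reactants: 3 tert-butyldimethyl{[(1R,5R)-3,3,5-trimethyl-4-methylidenecyclohexyl]oxy}silane; 6 (3S,6E)-3,7-dimethyl-8-oxooct-6-en-1-yl acetate
Product: 8 (13S)-2α-[(tert-butyldimethylsilyl)oxy]labda-5,7-dien-15-yl acetate, via aluminium alkoxide of the ene adduct 7 (not isolated)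
Conditions: Me2AlCl (2.5 equiv), CH2Cl2, −78 → −20 °C; then MeAlCl2 (2 equiv), −78 → 0 °C
Reagents that add atoms: none
Why: Proposed new method: the Me2AlCl-complexed aldehyde of 6 takes the only allylic hydrogen of 3 (on C10) in a carbonyl-ene reaction that forms C6–C7 and moves the alkene to C5=C10; MeAlCl2 then ionises the allylic aluminium alkoxide 7 to the 2-methylallyl cation C7–C8–C9, C10 of the tetrasubstituted alkene closes onto C9, and the tertiary C5 cation, whose only β-hydrogens are on C6, loses a proton to a methylaluminium species to give the conjugated 5,7-diene. The closest known reaction types are the two-fold ene annulation of methylenecycloalkanes with unsaturated carbonyl compounds under alkylaluminium halides and cation–olefin cyclisations started by ionisation of an allylic alcohol. Ring B closes in a 6-endo mode with respect to the C5=C10 alkene, with the three allyl carbons inside the new ring, which places the alkene at C7=C8. C9 and C10 are set together: the (E)-enal keeps C11 on the outer side of the allyl cation, and the least strained half-chair-like closure (C6 in the allyl plane, ring torsions about C8–C9 and C10–C5 of the same sign) should put H9 anti to the C10 methyl group. The face of C10 should be chosen by the C2 silyloxy group, which stays equatorial only if the C10 methyl group becomes axial on the β face, because closure on the other face would force it axial and syn to methyl groups on C4 and C10. The step needs 1,2- instead of 1,4-attack on the enal, which the hindered β-carbon of the α-methyl enal should secure, and ring closure faster than proton loss from the allyl cation, which the six-ring geometry and the nucleophilic tetrasubstituted alkene should secure.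

Step 6
Reactants: 8 (13S)-2α-[(tert-butyldimethylsilyl)oxy]labda-5,7-dien-15-yl acetate
Product: 9 (13S)-2α-[(tert-butyldimethylsilyl)oxy]labd-7-en-15-yl acetate (5α-H, 9α-H, 10β-CH3)
Conditions: H2 (1 atm), Raney Ni, EtOAc, rt
Reagents that add atoms: none
Why: Partial catalytic hydrogenation of a homoannular 5,7-diene, as practised on steroidal 5,7-dienes, should saturate the 5,6-double bond with hydrogen delivered from the α face opposite the axial C10 methyl group, which sets the trans ring fusion and leaves the hindered C7=C8 alkene.

Step 7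
Reactants: 9 (13S)-2α-[(tert-butyldimethylsilyl)oxy]labd-7-en-15-yl acetate
Product: 10 (13S)-2α-[(tert-butyldimethylsilyl)oxy]labd-7-en-15-ol
Conditions: K2CO3 (cat.), MeOH, rt
Reagents that add atoms: none
Why: Base-catalysed methanolysis (transesterification) cleaves the primary acetate while the secondary silyl ether and the trisubstituted alkene are inert.

Step 8
Reactants: 10 (13S)-2α-[(tert-butyldimethylsilyl)oxy]labd-7-en-15-ol; 11 (E)-caffeic acid, (2E)-3-(3,4-dihydroxyphenyl)prop-2-enoic acid
Product: 12 (13S)-2α-[(tert-butyldimethylsilyl)oxy]labd-7-en-15-yl (E)-caffeate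
Conditions: PPh3, DIAD, THF, 0 °C → rt
Reagents that add atoms: none
Why: Mitsunobu esterification activates the primary alcohol towards the carboxylate of caffeic acid, which is far more acidic than the catechol hydroxyl groups, so the ester should form without phenol protection and with the (E)-alkene intact.

Step 9
Reactants: 12 (13S)-2α-[(tert-butyldimethylsilyl)oxy]labd-7-en-15-yl (E)-caffeate
Product: 13 (13S)-2α-hydroxylabd-7-en-15-yl (E)-caffeate (2S,5S,9S,10S,13S), the target CNP0206083.1
Conditions: HF·pyridine, THF/pyridine, 0 °C → rt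
Reagents that add atoms: none
Why: Fluoride-induced desilylation under buffered conditions frees the C2 hydroxyl with retention (Si–O cleavage) and should leave the caffeate ester, the catechol and the C7=C8 alkene untouched.

Compound list
1 | (4R,6R)-4-hydroxy-2,2,6-trimethylcyclohexan-1-one (actinol) | O=C1C(C)(C)C[C@H](O)C[C@H]1C | starting material
2 | (4R,6R)-4-[(tert-butyldimethylsilyl)oxy]-2,2,6-trimethylcyclohexan-1-one | O=C1C(C)(C)C[C@H](O[Si](C)(C)C(C)(C)C)C[C@H]1C | intermediate
3 | tert-butyldimethyl{[(1R,5R)-3,3,5-trimethyl-4-methylidenecyclohexyl]oxy}silane | C=C1C(C)(C)C[C@H](O[Si](C)(C)C(C)(C)C)C[C@H]1C | intermediate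
4 | (S)-citronellol, (3S)-3,7-dimethyloct-6-en-1-ol | CC(C)=CCC[C@H](C)CCO | starting material
5 | (3S)-3,7-dimethyloct-6-en-1-yl acetate | CC(C)=CCC[C@H](C)CCOC(C)=O | intermediate
6 | (3S,6E)-3,7-dimethyl-8-oxooct-6-en-1-yl acetate | O=C/C(C)=C/CC[C@H](C)CCOC(C)=O | intermediate
7 | chloro(methyl)aluminium alkoxide of (3S,6E)-9-{(4R)-4-[(tert-butyldimethylsilyl)oxy]-2,6,6-trimethylcyclohex-1-en-1-yl}-8-hydroxy-3,7-dimethylnon-6-en-1-yl acetate (both C8 epimers; not isolated) | CC1=C(CC(O[Al](C)Cl)/C(C)=C/CC[C@H](C)CCOC(C)=O)C(C)(C)C[C@H](O[Si](C)(C)C(C)(C)C)C1 | intermediate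
8 | (13S)-2α-[(tert-butyldimethylsilyl)oxy]labda-5,7-dien-15-yl acetate (9α-H, 10β-CH3) | CC1=CC=C2C(C)(C)C[C@H](O[Si](C)(C)C(C)(C)C)C[C@]2(C)[C@H]1CC[C@H](C)CCOC(C)=O | intermediate
9 | (13S)-2α-[(tert-butyldimethylsilyl)oxy]labd-7-en-15-yl acetate (5α-H, 9α-H, 10β-CH3) | CC1=CC[C@H]2C(C)(C)C[C@H](O[Si](C)(C)C(C)(C)C)C[C@]2(C)[C@H]1CC[C@H](C)CCOC(C)=O | intermediate
10 | (13S)-2α-[(tert-butyldimethylsilyl)oxy]labd-7-en-15-ol | CC1=CC[C@H]2C(C)(C)C[C@H](O[Si](C)(C)C(C)(C)C)C[C@]2(C)[C@H]1CC[C@H](C)CCO | intermediate
11 | (E)-caffeic acid | OC(=O)/C=C/c1ccc(O)c(O)c1 | starting material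
12 | (13S)-2α-[(tert-butyldimethylsilyl)oxy]labd-7-en-15-yl (E)-caffeate | CC1=CC[C@H]2C(C)(C)C[C@H](O[Si](C)(C)C(C)(C)C)C[C@]2(C)[C@H]1CC[C@H](C)CCOC(=O)/C=C/c1ccc(O)c(O)c1 | intermediate
13 | (13S)-2α-hydroxylabd-7-en-15-yl (E)-caffeate (2S,5S,9S,10S,13S) | CC1=CC[C@H]2C(C)(C)C[C@H](O)C[C@]2(C)[C@H]1CC[C@H](C)CCOC(=O)/C=C/c1ccc(O)c(O)c1 | target

Total step count: 9
Longest linear sequence: 7 steps (steps 1, 2, 5, 6, 7, 8, 9 from 1; the branch from 4 is equally long through steps 3 and 4)

Steps most likely to fail

1. Step 5 (proposed new method).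
- What may go wrong: the alkene may attack the β-carbon of the enal (conjugate ene or oxa-[4+2] addition) instead of the carbonyl carbon. The allyl cation may lose a proton, take a methyl group from aluminium, or be diverted by homoallyl–cyclopropylcarbinyl participation of the C5=C10 alkene before C10 reaches C9. Closure may also occur on the other face of C10.
- Fallback: it sets out from 3 and 6 and separates the two events into operations of known type. The Me2AlCl-promoted carbonyl-ene reaction of the 1,1-disubstituted alkene with the aldehyde is run alone and worked up with aqueous NaHCO3. This gives the isolated ene adduct, (3S,6E)-9-{(4R)-4-[(tert-butyldimethylsilyl)oxy]-2,6,6-trimethylcyclohex-1-en-1-yl}-8-hydroxy-3,7-dimethylnon-6-en-1-yl acetate F1. F1 is then ionised on its own with SnCl4 and 2,6-di-tert-butyl-4-methylpyridine in CH2Cl2 at −78 °C, with no organoaluminium present. This cation–olefin cyclisation started from an allylic alcohol loses water and comes back to the route at diene 8.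

2. Step 6.
- What may go wrong: hydrogen may add 1,4 across the diene or to the C7=C8 bond, or arrive on the β face, and the catalyst may move the remaining alkene.
- Fallback: it sets out from 8 and uses electron transfer instead of a surface reaction (Li, NH3, THF, t-BuOH, −78 °C). The diene radical anion should be protonated axially at C5 from the α face and then at C6. The same conditions cleave the acetate, so step 7 is skipped and the sequence comes back at alcohol 10; no new compound is made (F0).

3. Step 8.
- What may go wrong: alkylation of the phenolic hydroxyl groups or consumption of the activated phosphonium species by the catechol may stall the esterification.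
- Fallback: it sets out from 10. Heating with Meldrum's acid in toluene at 90 °C gives the malonic acid half-ester 3-{[(13S)-2α-[(tert-butyldimethylsilyl)oxy]labd-7-en-15-yl]oxy}-3-oxopropanoic acid F2. Knoevenagel–Doebner condensation of F2 with 3,4-dihydroxybenzaldehyde (pyridine, piperidine cat., 50 °C) builds the (E)-cinnamate with loss of carbon dioxide and comes back at 12.

Further compounds
F1 | step 5 | (3S,6E)-9-{(4R)-4-[(tert-butyldimethylsilyl)oxy]-2,6,6-trimethylcyclohex-1-en-1-yl}-8-hydroxy-3,7-dimethylnon-6-en-1-yl acetate (both C8 epimers) | CC1=C(CC(O)/C(C)=C/CC[C@H](C)CCOC(C)=O)C(C)(C)C[C@H](O[Si](C)(C)C(C)(C)C)C1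
F0 | step 6 | none | none
F2 | step 8 | 3-{[(13S)-2α-[(tert-butyldimethylsilyl)oxy]labd-7-en-15-yl]oxy}-3-oxopropanoic acid | CC1=CC[C@H]2C(C)(C)C[C@H](O[Si](C)(C)C(C)(C)C)C[C@]2(C)[C@H]1CC[C@H](C)CCOC(=O)CC(=O)O
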